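**Retrosynthetic overview**
1. Oxazole (formed last): Robinson–Gabriel C–O closure of the keto amide Ar–C(=O)–CH2–NH–C(=O)–pyrrole; the ketone comes from benzylic DDQ/H2O oxidation of the N-acyl tryptamine.
2. Amide C–N: 6-bromo-4-methoxytryptamine plus 5-bromo-1H-pyrrole-2-carboxylic acid (bromopyrrole bought intact, so no late regioselective bromination).
3. Key C–C bond (side-chain Cα–Cβ): Henry nitroaldol condensation of 6-bromo-4-methoxyindole-3-carbaldehyde with nitromethane, then C=C and NO2 reduction.
4. Indole ring (formed first): Hemetsberger–Knittel sequence, i.e. aldol-type condensation of 4-bromo-2-methoxybenzaldehyde with methyl azidoacetate and nitrene C–H insertion, then saponification, decarboxylation and Vilsmeier C3 formylation.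
5. Ring order: benzene (bought) → indole five-membered ring → bromopyrrole (bought, attached as amide) → oxazole.

Assumption: the target has no stereocentre (it is achiral), so there is no enantiomer to control; the only stereo-elements on the route are two alkene geometries that are destroyed later.

**Route**

Step 1
Reactants: 1 4-bromo-2-methoxybenzaldehyde; 2 methyl azidoacetate
Product: 4 methyl (Z)-2-azido-3-(4-bromo-2-methoxyphenyl)prop-2-enoate, via aldol adduct 3 (not isolated)
Conditions: NaOMe (4 equiv), 2 (4 equiv), MeOH, −10 → 0 °C; pour onto ice-water, filter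
Reagents that add atoms: none
Why: Methoxide forms the ester enolate of 2, which adds to the non-enolisable aldehyde 1 and the adduct 3 loses hydroxide in the same pot (Knoevenagel-type aldol condensation, first stage of the Hemetsberger–Knittel indole synthesis) to give the favoured Z-alkene, with the low temperature protecting the azide.

Step 2
Reactants: 4 methyl (Z)-2-azido-3-(4-bromo-2-methoxyphenyl)prop-2-enoate
Product: 5 methyl 6-bromo-4-methoxy-1H-indole-2-carboxylate
Conditions: xylene, 140 °C, slow addition, about 0.05 M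
Reagents that add atoms: none
Why: Thermolysis expels N2 and the resulting nitrene inserts into the only free ortho C–H of the arene (Hemetsberger–Knittel cyclisation), so only the 4-methoxy-6-bromo pattern can form.

Step 3
Reactants: 5 methyl 6-bromo-4-methoxy-1H-indole-2-carboxylate
Product: 6 6-bromo-4-methoxy-1H-indole-2-carboxylic acid
Conditions: 2 M aq NaOH, MeOH/THF, 60 °C; then 2 M HCl to pH 2, filter
Reagents that add atoms: sodium hydroxide, [Na+].[OH-] (oxygen of the carboxyl OH)
Why: Plain ester saponification (BAc2) of an unhindered methyl ester, with nothing else in the molecule sensitive to aqueous base.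

Step 4
Reactants: 6 6-bromo-4-methoxy-1H-indole-2-carboxylic acid
Product: 7 6-bromo-4-methoxy-1H-indole
Conditions: Cu powder (0.2 equiv), quinoline, 210 °C, N2, until gas evolution stops; dilute HCl wash
Reagents that add atoms: none
Why: Copper-mediated protodecarboxylation of indole-2-carboxylic acids in quinoline is the classical end of a Hemetsberger sequence, and the aryl bromide and methyl ether tolerate it on short heating.

Step 5
Reactants: 7 6-bromo-4-methoxy-1H-indole
Product: 9 6-bromo-4-methoxy-1H-indole-3-carbaldehyde, via iminium salt 8 (not isolated)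
Conditions: POCl3 (1.2 equiv), DMF, 0 → 40 °C; then 2 M aq NaOH, 80 °C
Reagents that add atoms: N,N-dimethylformamide, CN(C)C=O (formyl carbon); water, O (aldehyde oxygen on hydrolysis)
Why: Vilsmeier–Haack formylation goes to C3, the most nucleophilic indole position (reinforced by the 4-methoxy group), and basic hydrolysis of iminium 8 releases the aldehyde.

Step 6
Reactants: 9 6-bromo-4-methoxy-1H-indole-3-carbaldehyde; 10 nitromethane
Product: 12 6-bromo-4-methoxy-3-[(E)-2-nitroethenyl]-1H-indole, via nitroaldol adduct 11 (not isolated)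
Conditions: MeNO2 (10, as solvent), NH4OAc (0.5 equiv), 100 °C, 1–2 h; cool, filter
Reagents that add atoms: none
Why: Henry (nitroaldol) reaction: the nitronate of 10 adds to the aldehyde and adduct 11 dehydrates spontaneously, pushed by the indole nitrogen, to the conjugated E-nitroalkene, which crystallises and drives the equilibrium.

Step 7
Reactants: 12 6-bromo-4-methoxy-3-[(E)-2-nitroethenyl]-1H-indole
Product: 13 6-bromo-4-methoxy-3-(2-nitroethyl)-1H-indole
Conditions: NaBH4 (4 equiv), THF/MeOH 9:1, 0 °C → rt, 12 added slowly to the hydride; AcOH quench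
Reagents that add atoms: none
Why: Conjugate hydride reduction of a nitroalkene by NaBH4 leaves the aryl bromide and nitro group alone, and excess hydride with inverse addition suppresses nitronate-to-nitroalkene dimerisation.

Step 8
Reactants: 13 6-bromo-4-methoxy-3-(2-nitroethyl)-1H-indole
Product: 14 2-(6-bromo-4-methoxy-1H-indol-3-yl)ethan-1-amine
Conditions: Zn dust (15 equiv), 2 M aq HCl, MeOH, 0 °C → rt; then aq NaOH to pH 12, extract
Reagents that add atoms: none
Why: Dissolving-metal (Zn/HCl) reduction takes an aliphatic nitro group to the primary amine without touching the aryl C–Br bond, which catalytic hydrogenation or hot LiAlH4 would put at risk.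

Step 9
Reactants: 14 2-(6-bromo-4-methoxy-1H-indol-3-yl)ethan-1-amine; 15 5-bromo-1H-pyrrole-2-carboxylic acid
Product: 17 5-bromo-N-[2-(6-bromo-4-methoxy-1H-indol-3-yl)ethyl]-1H-pyrrole-2-carboxamide, via benzotriazolyl ester 16 (not isolated)
Conditions: EDC·HCl (1.3 equiv), HOBt (1.3 equiv), iPr2NEt (2 equiv), DMF, 0 °C → rt
Reagents that add atoms: none
Why: Carbodiimide/HOBt amide coupling: the primary amine is far more nucleophilic than the indole or pyrrole N–H, so only the side-chain nitrogen is acylated by active ester 16.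

Step 10
Reactants: 17 5-bromo-N-[2-(6-bromo-4-methoxy-1H-indol-3-yl)ethyl]-1H-pyrrole-2-carboxamide
Product: 19 5-bromo-N-[2-(6-bromo-4-methoxy-1H-indol-3-yl)-2-oxoethyl]-1H-pyrrole-2-carboxamide, via carbinol 18 (not isolated)
Conditions: DDQ (2.2 equiv), THF/H2O 9:1, 0 °C → rt
Reagents that add atoms: water, O
Why: DDQ benzylic oxidation of a 3-alkylindole (Oikawa–Yonemitsu): hydride abstraction next to the electron-rich indole C3 gives a cation that water captures as carbinol 18, and a second DDQ oxidation stops at the 3-acylindole, which is deactivated towards further oxidation.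

Step 11
Reactants: 19 5-bromo-N-[2-(6-bromo-4-methoxy-1H-indol-3-yl)-2-oxoethyl]-1H-pyrrole-2-carboxamide
Product: 20 6-bromo-3-[2-(5-bromo-1H-pyrrol-2-yl)-1,3-oxazol-5-yl]-4-methoxy-1H-indole
Conditions: PPh3 (2.5 equiv), C2Cl6 (2.5 equiv), Et3N (5 equiv), MeCN, 0 °C → rt
Reagents that add atoms: none
Why: Robinson–Gabriel cyclodehydration of the 2-acylamino ketone under the mild, non-acidic Wipf conditions (chlorophosphonium activation, loss of the oxygen as Ph3P=O), which the acid-sensitive bromopyrrole and both free N–H groups tolerate.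

**Compound list**
1 | 4-bromo-2-methoxybenzaldehyde | COc1cc(Br)ccc1C=O | starting material
2 | methyl azidoacetate | COC(=O)CN=[N+]=[N-] | starting material
3 | methyl 2-azido-3-(4-bromo-2-methoxyphenyl)-3-hydroxypropanoate (aldol adduct, racemic diastereomer mixture) | COC(=O)C(N=[N+]=[N-])C(O)c1ccc(Br)cc1OC | intermediate (not isolated)
4 | methyl (Z)-2-azido-3-(4-bromo-2-methoxyphenyl)prop-2-enoate | COC(=O)/C(N=[N+]=[N-])=C/c1ccc(Br)cc1OC | intermediate
5 | methyl 6-bromo-4-methoxy-1H-indole-2-carboxylate | COC(=O)c1cc2c(OC)cc(Br)cc2[nH]1 | intermediate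
6 | 6-bromo-4-methoxy-1H-indole-2-carboxylic acid | OC(=O)c1cc2c(OC)cc(Br)cc2[nH]1 | intermediate
7 | 6-bromo-4-methoxy-1H-indole | COc1cc(Br)cc2[nH]ccc12 | intermediate
8 | N-[(6-bromo-4-methoxy-1H-indol-3-yl)methylidene]-N-methylmethanaminium salt (drawn as chloride) | COc1cc(Br)cc2[nH]cc(C=[N+](C)C)c12.[Cl-] | intermediate (not isolated)
9 | 6-bromo-4-methoxy-1H-indole-3-carbaldehyde | COc1cc(Br)cc2[nH]cc(C=O)c12 | intermediate
10 | nitromethane | C[N+](=O)[O-] | starting material
11 | 1-(6-bromo-4-methoxy-1H-indol-3-yl)-2-nitroethan-1-ol (nitroaldol adduct, racemic) | COc1cc(Br)cc2[nH]cc(C(O)C[N+](=O)[O-])c12 | intermediate (not isolated)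
12 | 6-bromo-4-methoxy-3-[(E)-2-nitroethenyl]-1H-indole | COc1cc(Br)cc2[nH]cc(/C=C/[N+](=O)[O-])c12 | intermediate
13 | 6-bromo-4-methoxy-3-(2-nitroethyl)-1H-indole | COc1cc(Br)cc2[nH]cc(CC[N+](=O)[O-])c12 | intermediate
14 | 2-(6-bromo-4-methoxy-1H-indol-3-yl)ethan-1-amine | COc1cc(Br)cc2[nH]cc(CCN)c12 | intermediate
15 | 5-bromo-1H-pyrrole-2-carboxylic acid | OC(=O)c1ccc(Br)[nH]1 | starting material
16 | 1H-benzotriazol-1-yl 5-bromo-1H-pyrrole-2-carboxylate | O=C(On1nnc2ccccc12)c1ccc(Br)[nH]1 | intermediate (not isolated)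
17 | 5-bromo-N-[2-(6-bromo-4-methoxy-1H-indol-3-yl)ethyl]-1H-pyrrole-2-carboxamide | COc1cc(Br)cc2[nH]cc(CCNC(=O)c3ccc(Br)[nH]3)c12 | intermediate
18 | 5-bromo-N-[2-(6-bromo-4-methoxy-1H-indol-3-yl)-2-hydroxyethyl]-1H-pyrrole-2-carboxamide (racemic) | COc1cc(Br)cc2[nH]cc(C(O)CNC(=O)c3ccc(Br)[nH]3)c12 | intermediate (not isolated)
19 | 5-bromo-N-[2-(6-bromo-4-methoxy-1H-indol-3-yl)-2-oxoethyl]-1H-pyrrole-2-carboxamide | COc1cc(Br)cc2[nH]cc(C(=O)CNC(=O)c3ccc(Br)[nH]3)c12 | intermediate
20 | 6-bromo-3-[2-(5-bromo-1H-pyrrol-2-yl)-1,3-oxazol-5-yl]-4-methoxy-1H-indole (achiral) | COc1cc(Br)cc2[nH]cc(-c3cnc(-c4ccc(Br)[nH]4)o3)c12 | target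

**Summary**
Total step count: 11. Longest linear sequence: 11 steps (1 → 20); compounds 2, 10 and 15 enter in steps 1, 6 and 9.

Steps most likely to fail:

Step 4 (decarboxylation at about 210 °C: tarring or partial loss of bromine). The fallback sets out from ester 5 and comes back at indole 7, replacing loss of CO2 by loss of CO under neutral conditions. Reduce 5 with DIBAL-H (THF, −78 → 0 °C) to (6-bromo-4-methoxy-1H-indol-2-yl)methanol F1. Oxidise it with activated MnO2 (CH2Cl2, rt) to 6-bromo-4-methoxy-1H-indole-2-carbaldehyde F2. Remove the formyl group by Tsuji–Wilkinson decarbonylation (RhCl(PPh3)3, toluene, 110 °C) to give 7.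

Step 10 (DDQ oxidation: incomplete reaction, or attack on the pyrrole). The fallback sets out from aldehyde 9 and comes back at keto amide 19. It keeps the oxygen of the nitroaldol adduct instead of eliminating it and re-oxidising later.
- Protect 9 with Boc2O and cat. DMAP (MeCN) as tert-butyl 6-bromo-3-formyl-4-methoxy-1H-indole-1-carboxylate F3, which behaves as a normal aryl aldehyde.
- Base-catalysed Henry addition of nitromethane 10 (cat. DBU, THF, 0 °C) then stops at tert-butyl 6-bromo-3-(1-hydroxy-2-nitroethyl)-4-methoxy-1H-indole-1-carboxylate F4.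
- Zn/AcOH reduction gives tert-butyl 3-(2-amino-1-hydroxyethyl)-6-bromo-4-methoxy-1H-indole-1-carboxylate F5.
- EDC/HOBt coupling with acid 15 gives tert-butyl 6-bromo-3-{2-[(5-bromo-1H-pyrrole-2-carbonyl)amino]-1-hydroxyethyl}-4-methoxy-1H-indole-1-carboxylate F6.
- Dess–Martin periodinane (CH2Cl2, NaHCO3) gives tert-butyl 6-bromo-3-[N-(5-bromo-1H-pyrrole-2-carbonyl)glycyl]-4-methoxy-1H-indole-1-carboxylate F7.
- TFA/CH2Cl2 at 0 °C removes the Boc group to give 19.

Step 11 (cyclodehydration: sluggish vinylogous-amide ketone, or the bromopyrrole suffers). The fallback sets out from amide 17 and comes back at target 20 by oxidative cyclisation in place of cyclodehydration, skipping 19. Treat 17 with DDQ (3 equiv) in anhydrous dioxane at reflux. Without water, the cation at the indole benzylic carbon is captured by the amide oxygen to give 5-(6-bromo-4-methoxy-1H-indol-3-yl)-2-(5-bromo-1H-pyrrol-2-yl)-4,5-dihydro-1,3-oxazole F8 in the flask, and further DDQ dehydrogenates it to 20. Reaching step 11 already shows that DDQ chemistry works on this substrate.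

**Further compounds**
F1 | step 4 | (6-bromo-4-methoxy-1H-indol-2-yl)methanol | COc1cc(Br)cc2[nH]c(CO)cc12
F2 | step 4 | 6-bromo-4-methoxy-1H-indole-2-carbaldehyde | COc1cc(Br)cc2[nH]c(C=O)cc12
F3 | step 10 | tert-butyl 6-bromo-3-formyl-4-methoxy-1H-indole-1-carboxylate | COc1cc(Br)cc2c1c(C=O)cn2C(=O)OC(C)(C)C
F4 | step 10 | tert-butyl 6-bromo-3-(1-hydroxy-2-nitroethyl)-4-methoxy-1H-indole-1-carboxylate (racemic) | COc1cc(Br)cc2c1c(C(O)C[N+](=O)[O-])cn2C(=O)OC(C)(C)C
F5 | step 10 | tert-butyl 3-(2-amino-1-hydroxyethyl)-6-bromo-4-methoxy-1H-indole-1-carboxylate (racemic) | COc1cc(Br)cc2c1c(C(O)CN)cn2C(=O)OC(C)(C)C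
F6 | step 10 | tert-butyl 6-bromo-3-{2-[(5-bromo-1H-pyrrole-2-carbonyl)amino]-1-hydroxyethyl}-4-methoxy-1H-indole-1-carboxylate (racemic) | COc1cc(Br)cc2c1c(C(O)CNC(=O)c1ccc(Br)[nH]1)cn2C(=O)OC(C)(C)C
F7 | step 10 | tert-butyl 6-bromo-3-[N-(5-bromo-1H-pyrrole-2-carbonyl)glycyl]-4-methoxy-1H-indole-1-carboxylate | COc1cc(Br)cc2c1c(C(=O)CNC(=O)c1ccc(Br)[nH]1)cn2C(=O)OC(C)(C)C
F8 | step 11 | 5-(6-bromo-4-methoxy-1H-indol-3-yl)-2-(5-bromo-1H-pyrrol-2-yl)-4,5-dihydro-1,3-oxazole (racemic) | COc1cc(Br)cc2[nH]cc(C3CN=C(c4ccc(Br)[nH]4)O3)c12
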